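**Retrosynthetic overview**
1. Target 21 ⇐ phenol 20 by oxidative dearomatisation in methanol, which installs C1'–OMe last.
2. 20 ⇐ anti-1,3-diol 16 by C9 deoxygenation (CH2OH → CH3), C7 acetylation and desilylation.
3. Key C7–C8 bond: intermolecular Evans anti-aldol of N-arylacetyl oxazolidinone 12 with veratraldehyde 13, setting C7 and C8.
4. Imide 12 ⇐ aryl bromide 6 + zinc enolate 7; the allyl group comes from an aromatic Claisen rearrangement of ether 3.
5. Ring order: no ring is built. Both carbocycles are bought as arenes, and ring A (the dienone) is unveiled from its arene in the final step.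

Assumption: neolignan locants are used (C7 = CH–OAc, C8 = CH–CH3, C9 = the C8 methyl carbon, C1' = quaternary C–OMe, C6' = C–OMe next to it); the target is (7R,8R,1'R). "ArSi" = 2-methoxy-5-(prop-2-en-1-yl)-4-{[tri(propan-2-yl)silyl]oxy}phenyl. Compounds 1, 2, 7, 10 and 13 are bought.

Step 1
Reactants: 1 4-bromo-3-methoxyphenol; 2 allyl bromide (3-bromoprop-1-ene)
Product: 3 1-bromo-2-methoxy-4-(prop-2-en-1-yloxy)benzene
Conditions: K2CO3, acetone, reflux
Reagents that add atoms: none
Why: Williamson ether synthesis, SN2 attack of the phenoxide on the allylic bromide.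

Step 2
Reactants: 3 1-bromo-2-methoxy-4-(prop-2-en-1-yloxy)benzene
Product: 5 4-bromo-5-methoxy-2-(prop-2-en-1-yl)phenol, via ortho-dienone 4 (not isolated)
Conditions: PhNEt2, 195 °C
Reagents that add atoms: none
Why: Aromatic Claisen rearrangement ([3,3]-sigmatropic shift, then tautomerisation) to the open ortho position rather than the one flanked by the methoxy group, as with allyl 3,4-dimethoxyphenyl ether; the minor regioisomer is removed by chromatography.

Step 3
Reactants: 5 4-bromo-5-methoxy-2-(prop-2-en-1-yl)phenol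
Product: 6 [4-bromo-5-methoxy-2-(prop-2-en-1-yl)phenoxy]tri(propan-2-yl)silane
Conditions: i-Pr3SiCl, imidazole, DMF, rt
Reagents that add atoms: chlorotri(propan-2-yl)silane CC(C)[Si](Cl)(C(C)C)C(C)C
Why: Imidazole-promoted O-silylation; the aryl triisopropylsilyl ether survives zinc enolates, CF3CO2H, Lewis acids and hydrides and is later removed by fluoride without touching an acetate.

Step 4
Reactants: 6 [4-bromo-5-methoxy-2-(prop-2-en-1-yl)phenoxy]tri(propan-2-yl)silane; 7 (2-tert-butoxy-2-oxoethyl)zinc bromide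
Product: 8 tert-butyl 2-(ArSi)acetate
Conditions: Pd(dba)2 (2 mol %), P(t-Bu)3 (4 mol %), THF, rt to 50 °C
Reagents that add atoms: none
Why: Palladium-catalysed Negishi-type cross-coupling of the Reformatsky zinc enolate with the aryl bromide (ester α-arylation) under neutral conditions that leave the silyl ether and the allyl group alone.

Step 5
Reactants: 8 tert-butyl 2-(ArSi)acetate
Product: 9 2-(ArSi)acetic acid
Conditions: CF3CO2H, CH2Cl2, 0 °C to rt
Reagents that add atoms: none
Why: Acidolysis of the tert-butyl ester (loss of 2-methylpropene), which the aryl silyl ether tolerates.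

Step 6
Reactants: 9 2-(ArSi)acetic acid; 10 (4R)-4-benzyl-1,3-oxazolidin-2-one
Product: 12 (4R)-4-benzyl-3-[2-(ArSi)acetyl]-1,3-oxazolidin-2-one, via mixed pivalic anhydride 11 (not isolated)
Conditions: t-BuCOCl, Et3N, THF, −20 °C; then LiCl, 10, −20 °C to rt
Reagents that add atoms: none
Why: Mixed-anhydride N-acylation of the Evans auxiliary; the hindered pivaloyl carbonyl directs attack to the arylacetyl carbonyl.

Step 7
Reactants: 12 (4R)-4-benzyl-3-[2-(ArSi)acetyl]-1,3-oxazolidin-2-one; 13 3,4-dimethoxybenzaldehyde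
Product: 15 (4R)-4-benzyl-3-[(2S,3R)-2-(ArSi)-3-(3,4-dimethoxyphenyl)-3-hydroxypropanoyl]-1,3-oxazolidin-2-one, via trimethylsilyl ether 14 (not isolated)
Conditions: MgCl2 (20 mol %), Et3N, Me3SiCl, EtOAc, rt; then citric acid, MeOH, 0 °C
Reagents that add atoms: none
Why: Evans magnesium-halide-catalysed anti-aldol, the key intermolecular C7–C8 bond formation: the magnesium-chelated Z-enolate reacts through a boat transition state on the face opposite the auxiliary benzyl group (the same α-facial sense as Evans alkylation), so the (R)-auxiliary gives C8 = (2S) and the anti relationship gives C7 = (3R), while silylation of the aldolate prevents retro-aldol.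

Step 8
Reactants: 15 anti-aldol imide
Product: 16 (1R,2R)-2-(ArSi)-1-(3,4-dimethoxyphenyl)propane-1,3-diol
Conditions: LiBH4, MeOH (1 equiv), THF, 0 °C
Reagents that add atoms: none
Why: Reductive cleavage of the N-acyloxazolidinone to the primary alcohol with recovery of the auxiliary; no stereocentre is touched (the C8 descriptor becomes R only because CH2OH now ranks below C7).

Step 9
Reactants: 16 (1R,2R)-2-(ArSi)-1-(3,4-dimethoxyphenyl)propane-1,3-diol
Product: 17 (2R,3R)-2-(ArSi)-3-(3,4-dimethoxyphenyl)-3-hydroxypropyl 4-methylbenzenesulfonate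
Conditions: TsCl, Et3N, DMAP (cat.), CH2Cl2, 0 °C
Reagents that add atoms: 4-methylbenzenesulfonyl chloride Cc1ccc(cc1)S(Cl)(=O)=O
Why: Chemoselective sulfonylation of the unhindered primary hydroxyl over the hindered secondary benzylic one.

Step 10
Reactants: 17 primary tosylate
Product: 18 (1R,2S)-2-(ArSi)-1-(3,4-dimethoxyphenyl)propan-1-ol
Conditions: LiEt3BH, THF, 0 °C to rt
Reagents that add atoms: none
Why: SN2 hydride displacement of the primary tosylate turns C9 into the methyl group faster than the alkoxide can close an oxetane (C8 is untouched; its descriptor becomes S because CH3 ranks below the aryl group).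

Step 11
Reactants: 18 (1R,2S)-2-(ArSi)-1-(3,4-dimethoxyphenyl)propan-1-ol
Product: 19 (1R,2S)-2-(ArSi)-1-(3,4-dimethoxyphenyl)propyl acetate
Conditions: Ac2O, pyridine, DMAP (cat.), CH2Cl2, rt
Reagents that add atoms: acetic anhydride CC(=O)OC(C)=O
Why: DMAP-catalysed O-acylation of the secondary alcohol with retention at C7, done while the phenol is still masked.

Step 12
Reactants: 19 (1R,2S)-2-(ArSi)-1-(3,4-dimethoxyphenyl)propyl acetate
Product: 20 (1R,2S)-1-(3,4-dimethoxyphenyl)-2-[4-hydroxy-2-methoxy-5-(prop-2-en-1-yl)phenyl]propyl acetate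
Conditions: Bu4NF, AcOH, THF, 0 °C
Reagents that add atoms: none
Why: Fluoride desilylation of the aryl silyl ether, buffered with acetic acid so that the phenoxide does not attack the acetate.

Step 13
Reactants: 20 (1R,2S)-1-(3,4-dimethoxyphenyl)-2-[4-hydroxy-2-methoxy-5-(prop-2-en-1-yl)phenyl]propyl acetate
Product: 21 (1R,2R)-1-(3,4-dimethoxyphenyl)-2-[(1R)-1,2-dimethoxy-4-oxo-5-(prop-2-en-1-yl)cyclohexa-2,5-dien-1-yl]propyl acetate
Conditions: PhI(OAc)2, MeOH, 0 °C
Reagents that add atoms: methanol CO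
Why: Hypervalent (trivalent) iodine oxidative dearomatisation of a para-alkylphenol: methanol captures the phenoxonium-type intermediate at the alkyl-bearing para carbon to give the para-quinol methyl ether, but C1' forms under only weak control from C8, so both C1' epimers are expected and the (1'R) epimer 21 is isolated by chromatography and assigned by NOE and comparison with the natural product (the C8 descriptor returns to R only by priority change).

**Compound list**
1 | 4-bromo-3-methoxyphenol | COc1cc(O)ccc1Br | starting material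
2 | allyl bromide (3-bromoprop-1-ene) | C=CCBr | starting material
3 | 1-bromo-2-methoxy-4-(prop-2-en-1-yloxy)benzene | C=CCOc1ccc(Br)c(OC)c1 | intermediate
4 | 6-allyl-4-bromo-3-methoxycyclohexa-2,4-dien-1-one (racemic, not isolated) | C=CCC1C=C(Br)C(OC)=CC1=O | intermediate
5 | 4-bromo-5-methoxy-2-(prop-2-en-1-yl)phenol | C=CCc1cc(Br)c(OC)cc1O | intermediate
6 | [4-bromo-5-methoxy-2-(prop-2-en-1-yl)phenoxy]tri(propan-2-yl)silane | C=CCc1cc(Br)c(OC)cc1O[Si](C(C)C)(C(C)C)C(C)C | intermediate
7 | (2-tert-butoxy-2-oxoethyl)zinc bromide | CC(C)(C)OC(=O)C[Zn]Br | starting material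
8 | tert-butyl 2-[2-methoxy-5-(prop-2-en-1-yl)-4-{[tri(propan-2-yl)silyl]oxy}phenyl]acetate | C=CCc1cc(CC(=O)OC(C)(C)C)c(OC)cc1O[Si](C(C)C)(C(C)C)C(C)C | intermediate
9 | 2-[2-methoxy-5-(prop-2-en-1-yl)-4-{[tri(propan-2-yl)silyl]oxy}phenyl]acetic acid | C=CCc1cc(CC(O)=O)c(OC)cc1O[Si](C(C)C)(C(C)C)C(C)C | intermediate
10 | (4R)-4-benzyl-1,3-oxazolidin-2-one | O=C1N[C@H](Cc2ccccc2)CO1 | starting material
11 | 2-[2-methoxy-5-(prop-2-en-1-yl)-4-{[tri(propan-2-yl)silyl]oxy}phenyl]acetic 2,2-dimethylpropanoic anhydride (not isolated) | C=CCc1cc(CC(=O)OC(=O)C(C)(C)C)c(OC)cc1O[Si](C(C)C)(C(C)C)C(C)C | intermediate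
12 | (4R)-4-benzyl-3-{2-[2-methoxy-5-(prop-2-en-1-yl)-4-{[tri(propan-2-yl)silyl]oxy}phenyl]acetyl}-1,3-oxazolidin-2-one | C=CCc1cc(CC(=O)N2[C@H](Cc3ccccc3)COC2=O)c(OC)cc1O[Si](C(C)C)(C(C)C)C(C)C | intermediate
13 | 3,4-dimethoxybenzaldehyde | COc1ccc(C=O)cc1OC | starting material
14 | (4R)-4-benzyl-3-[(2S,3R)-3-(3,4-dimethoxyphenyl)-2-[2-methoxy-5-(prop-2-en-1-yl)-4-{[tri(propan-2-yl)silyl]oxy}phenyl]-3-[(trimethylsilyl)oxy]propanoyl]-1,3-oxazolidin-2-one (not isolated) | C=CCc1cc([C@H](C(=O)N2[C@H](Cc3ccccc3)COC2=O)[C@@H](O[Si](C)(C)C)c4ccc(OC)c(OC)c4)c(OC)cc1O[Si](C(C)C)(C(C)C)C(C)C | intermediate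
15 | (4R)-4-benzyl-3-[(2S,3R)-3-(3,4-dimethoxyphenyl)-3-hydroxy-2-[2-methoxy-5-(prop-2-en-1-yl)-4-{[tri(propan-2-yl)silyl]oxy}phenyl]propanoyl]-1,3-oxazolidin-2-one | C=CCc1cc([C@H](C(=O)N2[C@H](Cc3ccccc3)COC2=O)[C@@H](O)c4ccc(OC)c(OC)c4)c(OC)cc1O[Si](C(C)C)(C(C)C)C(C)C | intermediate
16 | (1R,2R)-1-(3,4-dimethoxyphenyl)-2-[2-methoxy-5-(prop-2-en-1-yl)-4-{[tri(propan-2-yl)silyl]oxy}phenyl]propane-1,3-diol | C=CCc1cc([C@H](CO)[C@@H](O)c2ccc(OC)c(OC)c2)c(OC)cc1O[Si](C(C)C)(C(C)C)C(C)C | intermediate
17 | (2R,3R)-3-(3,4-dimethoxyphenyl)-3-hydroxy-2-[2-methoxy-5-(prop-2-en-1-yl)-4-{[tri(propan-2-yl)silyl]oxy}phenyl]propyl 4-methylbenzenesulfonate | C=CCc1cc([C@H](COS(=O)(=O)c2ccc(C)cc2)[C@@H](O)c3ccc(OC)c(OC)c3)c(OC)cc1O[Si](C(C)C)(C(C)C)C(C)C | intermediate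
18 | (1R,2S)-1-(3,4-dimethoxyphenyl)-2-[2-methoxy-5-(prop-2-en-1-yl)-4-{[tri(propan-2-yl)silyl]oxy}phenyl]propan-1-ol | C=CCc1cc([C@H](C)[C@@H](O)c2ccc(OC)c(OC)c2)c(OC)cc1O[Si](C(C)C)(C(C)C)C(C)C | intermediate
19 | (1R,2S)-1-(3,4-dimethoxyphenyl)-2-[2-methoxy-5-(prop-2-en-1-yl)-4-{[tri(propan-2-yl)silyl]oxy}phenyl]propyl acetate | C=CCc1cc([C@H](C)[C@@H](OC(C)=O)c2ccc(OC)c(OC)c2)c(OC)cc1O[Si](C(C)C)(C(C)C)C(C)C | intermediate
20 | (1R,2S)-1-(3,4-dimethoxyphenyl)-2-[4-hydroxy-2-methoxy-5-(prop-2-en-1-yl)phenyl]propyl acetate | C=CCc1cc([C@H](C)[C@@H](OC(C)=O)c2ccc(OC)c(OC)c2)c(OC)cc1O | intermediate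
21 | (1R,2R)-1-(3,4-dimethoxyphenyl)-2-[(1R)-1,2-dimethoxy-4-oxo-5-(prop-2-en-1-yl)cyclohexa-2,5-dien-1-yl]propyl acetate | C=CCC1=C[C@@](OC)([C@H](C)[C@@H](OC(C)=O)c2ccc(OC)c(OC)c2)C(OC)=CC1=O | target

**Totals**
Total step count: 13. Longest linear sequence: 13 steps (1 → 21).

**Three steps most likely to fail**

Step 13 (C1' configuration). Solvent methanol can attack either face of the dearomatised ring. With H8 lying in the ring plane beside the C6' methoxy group (least 1,3-allylic strain), the 1'R face is the one on the side of the bulkier C7 branch, so the wanted epimer may even be the minor one and must be separated. Fallback: starting from phenol 20, the oxidation is run without an external nucleophile (PhI(OCOCF3)2, (CF3)2CHOH/CH2Cl2, −20 °C). The carbonyl oxygen of the C7 acetate should then capture C1' intramolecularly through a six-membered acetoxonium ion, delivering oxygen from the C7 side, which is the 1'R face. Quenching with aqueous NaHCO3 opens the acetoxonium ion to the tertiary quinol that keeps the acetate on O7, (1R,2R)-1-(3,4-dimethoxyphenyl)-2-[(1R)-1-hydroxy-2-methoxy-4-oxo-5-(prop-2-en-1-yl)cyclohexa-2,5-dien-1-yl]propyl acetate F1. Purdie methylation of the tertiary hydroxyl (MeI, Ag2O, MeCN, rt) then returns to the route at the target 21. This fallback is untested reasoning, not precedent.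

Step 7 (anti-aldol of an α-aryl imide). The magnesium-catalysed anti-aldol is established for N-propionyl imides with aromatic aldehydes. The more acidic arylacetyl imide and the electron-rich aldehyde may lower conversion or selectivity, and the facial sense should be confirmed on a small scale. Fallback: starting from acid 9, double deprotonation with i-PrMgCl (2.2 equiv, THF, 0 °C to rt) gives the magnesium enediolate, which adds to 13 in an Ivanov reaction. Its closed Zimmerman–Traxler chair transition state places both aryl groups equatorial and gives the anti hydroxy acid as a racemate. The racemate is resolved by preparative chromatography on a chiral stationary phase (or by crystallising the 1-phenylethylammonium salt, using the amine enantiomer that deposits the wanted acid) to give (2S,3R)-3-(3,4-dimethoxyphenyl)-3-hydroxy-2-[2-methoxy-5-(prop-2-en-1-yl)-4-{[tri(propan-2-yl)silyl]oxy}phenyl]propanoic acid F2. Reduction with LiAlH4 (THF, 0 °C) returns to the route at diol 16.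

Step 10 (hydride displacement). The primary tosylate sits β to a very electron-rich aryl group and γ to a free hydroxyl, so aryl participation (1,2-aryl shift) or oxetane formation could compete with direct SN2 reduction. Fallback: starting from diol 16, I2, PPh3 and imidazole (THF, 0 °C) convert the primary hydroxyl selectively into the iodide (1R,2S)-1-(3,4-dimethoxyphenyl)-3-iodo-2-[2-methoxy-5-(prop-2-en-1-yl)-4-{[tri(propan-2-yl)silyl]oxy}phenyl]propan-1-ol F3. Radical-chain reduction with Bu3SnH and AIBN (toluene, 80 °C) removes the iodine; hydrogen transfer from the stannane is far faster than a neophyl-type aryl shift. This returns to the route at alcohol 18.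

Further compounds
F1 | step 13 | (1R,2R)-1-(3,4-dimethoxyphenyl)-2-[(1R)-1-hydroxy-2-methoxy-4-oxo-5-(prop-2-en-1-yl)cyclohexa-2,5-dien-1-yl]propyl acetate | C=CCC1=C[C@@](O)([C@H](C)[C@@H](OC(C)=O)c2ccc(OC)c(OC)c2)C(OC)=CC1=O
F2 | step 7 | (2S,3R)-3-(3,4-dimethoxyphenyl)-3-hydroxy-2-[2-methoxy-5-(prop-2-en-1-yl)-4-{[tri(propan-2-yl)silyl]oxy}phenyl]propanoic acid | C=CCc1cc([C@H](C(O)=O)[C@@H](O)c2ccc(OC)c(OC)c2)c(OC)cc1O[Si](C(C)C)(C(C)C)C(C)C
F3 | step 10 | (1R,2S)-1-(3,4-dimethoxyphenyl)-3-iodo-2-[2-methoxy-5-(prop-2-en-1-yl)-4-{[tri(propan-2-yl)silyl]oxy}phenyl]propan-1-ol | C=CCc1cc([C@H](CI)[C@@H](O)c2ccc(OC)c(OC)c2)c(OC)cc1O[Si](C(C)C)(C(C)C)C(C)C
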